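**Strategy.** The carbocycle (C4a–C5–C6–C7–C8–C8a) carries its side chain at C5, directly beside ring-fusion carbon C4a. The route exploits this: the cyclohexane ring is drawn from a cis-fused cycloheptanone, and a photochemical Wolff rearrangement of its α-diazoketone lets C4a migrate, contracts the seven-membered ring to the six-membered one, extrudes the carbonyl carbon as C1′ of the side chain and sets C5 on ketonisation. The precursor, an N-Boc decahydrocyclohepta[b]pyridin-5-one, comes from cycloheptane-1,3-dione and an aminohydroxylation-derived amino alcohol; hydrogenation relays C4a and C8a from C2 and C3. Cross-metathesis, hydrogenation and an inverting Mitsunobu esterification at C3 complete the target.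

Key step: step 9

Remark: ethyl crotonate, cycloheptane-1,3-dione, (R)-1,2-epoxypentane and (E)-oct-2-enoic acid are assumed to be commercial; operations telescoped without purification of the intermediate are counted as one step.

**Step 1**
Reactants: 1 ethyl (2E)-but-2-enoate
Product: 2 ethyl (2S,3R)-3-[(tert-butoxycarbonyl)amino]-2-hydroxybutanoate
Conditions: BocNH2, t-BuOCl, NaOH, K2OsO2(OH)4 (4 mol %), (DHQD)2PHAL (5 mol %), n-PrOH/H2O 1:1, 0 °C
Reagents that add atoms: tert-butyl carbamate NC(=O)OC(C)(C)C; water O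
Why: Sharpless asymmetric aminohydroxylation adds N and O syn across the (E)-alkene with nitrogen going to C3, and the (DHQD)2PHAL ligand should select the face that gives the (2S,3R) syn amino alcohol, which fixes C2 of the target and supplies C3 in the configuration that step 16 inverts.

**Step 2**
Reactants: 2 ethyl (2S,3R)-3-[(tert-butoxycarbonyl)amino]-2-hydroxybutanoate
Product: 3 ethyl (2S,3R)-2-(benzyloxy)-3-[(tert-butoxycarbonyl)amino]butanoate
Conditions: BnBr, Ag2O, CH2Cl2, rt, dark
Reagents that add atoms: benzyl bromide BrCc1ccccc1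
Why: Ag2O-promoted Williamson etherification benzylates the secondary hydroxyl without a strong base, so the carbamate N–H should not be alkylated, no oxazolidinone should form and both stereocentres stay untouched.

**Step 3**
Reactants: 3 ethyl (2S,3R)-2-(benzyloxy)-3-[(tert-butoxycarbonyl)amino]butanoate
Product: 4 tert-butyl N-[(2R,3S)-3-(benzyloxy)-4-hydroxybutan-2-yl]carbamate
Conditions: LiBH4, THF, 0 °C to rt; aq NH4Cl
Reagents that add atoms: none
Why: Hydride reduction with LiBH4 converts the ester into the primary alcohol chemoselectively beside the carbamate and the benzyl ether.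

**Step 4**
Reactants: 4 tert-butyl N-[(2R,3S)-3-(benzyloxy)-4-hydroxybutan-2-yl]carbamate; 5 cycloheptane-1,3-dione
Product: 7 3-{[(2R,3S)-3-(benzyloxy)-4-hydroxybutan-2-yl]amino}cyclohept-2-en-1-one, via amine hydrochloride 6 (not isolated)
Conditions: HCl (4 M in 1,4-dioxane), rt; evaporate; then 5, Et3N, toluene, reflux, Dean–Stark trap
Reagents that add atoms: hydrogen chloride Cl (chloride of 6)
Why: Acidolysis removes the Boc group and the liberated primary amine condenses with the 1,3-diketone to the vinylogous amide (enaminone formation) while water is removed azeotropically.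

**Step 5**
Reactants: 7 3-{[(2R,3S)-3-(benzyloxy)-4-hydroxybutan-2-yl]amino}cyclohept-2-en-1-one
Product: 9 (2R,3R)-3-(benzyloxy)-2-methyl-1,2,3,4,6,7,8,9-octahydro-5H-cyclohepta[b]pyridin-5-one, via mesylate 8 (not isolated)
Conditions: MsCl, Et3N, MeCN, 0 °C; then DBU, 70 °C
Reagents that add atoms: methanesulfonyl chloride CS(=O)(=O)Cl (mesyl group of 8)
Why: After mesylation of the primary alcohol the nucleophilic α-carbon of the vinylogous amide should close the piperidine ring by intramolecular 6-exo-tet C-alkylation (alkylative enaminone cyclisation), since N-alkylation would give a four-membered and O-alkylation an eight-membered ring.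

**Step 6**
Reactants: 9 (2R,3R)-3-(benzyloxy)-2-methyl-1,2,3,4,6,7,8,9-octahydro-5H-cyclohepta[b]pyridin-5-one
Product: 10 (2R,3R,4aS,9aS)-3-(benzyloxy)-2-methyldecahydro-5H-cyclohepta[b]pyridin-5-one
Conditions: H2 (4 atm), Pt/C, AcOH, rt; then aq NaHCO3
Reagents that add atoms: none
Why: Heterogeneous hydrogenation of the tetrasubstituted enaminone C=C should deliver both hydrogens syn from the face opposite the C2 methyl and C3 benzyloxy groups (both on one face), giving the cis ring fusion with H4a and H9a cis to H2, while platinum in acetic acid spares the benzyl ether.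

**Step 7**
Reactants: 10 (2R,3R,4aS,9aS)-3-(benzyloxy)-2-methyldecahydro-5H-cyclohepta[b]pyridin-5-one
Product: 11 tert-butyl (2R,3R,4aS,9aS)-3-(benzyloxy)-2-methyl-5-oxodecahydro-1H-cyclohepta[b]pyridine-1-carboxylate
Conditions: Boc2O, 1,4-dioxane, 60 °C
Reagents that add atoms: di-tert-butyl dicarbonate CC(C)(C)OC(=O)OC(=O)OC(C)(C)C
Why: Carbamate formation on the hindered secondary amine with warm Boc2O masks the nitrogen for the enolate, carbene and ketene chemistry that follows.

**Step 8**
Reactants: 11 tert-butyl (2R,3R,4aS,9aS)-3-(benzyloxy)-2-methyl-5-oxodecahydro-1H-cyclohepta[b]pyridine-1-carboxylate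
Product: 13 tert-butyl (2R,3R,4aS,9aS)-3-(benzyloxy)-6-diazo-2-methyl-5-oxodecahydro-1H-cyclohepta[b]pyridine-1-carboxylate, via trifluoroacetyl ketone 12 (not isolated)
Conditions: LiN(SiMe3)2, THF, −78 °C, then CF3CO2CH2CF3; aq HCl work-up; MsN3, Et3N, H2O (1 equiv), MeCN, rt
Reagents that add atoms: 2,2,2-trifluoroethyl trifluoroacetate O=C(OCC(F)(F)F)C(F)(F)F (trifluoroacetyl group of 12); methanesulfonyl azide CS(=O)(=O)N=[N+]=[N-]
Why: Detrifluoroacetylative diazo transfer (Regitz type): kinetic deprotonation should occur at the C6 methylene and not at the tertiary C4a–H, Claisen acylation activates that carbon, and the sulfonyl azide then transfers the diazo group with loss of the trifluoroacetyl group.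

**Step 9**
Reactants: 13 tert-butyl (2R,3R,4aS,9aS)-3-(benzyloxy)-6-diazo-2-methyl-5-oxodecahydro-1H-cyclohepta[b]pyridine-1-carboxylate
Product: 15 1-tert-butyl 5-methyl (2R,3R,4aR,5R,8aS)-3-(benzyloxy)-2-methyloctahydroquinoline-1,5(2H)-dicarboxylate, via ketene 14 (not isolated)
Conditions: hν (medium-pressure Hg lamp, Pyrex filter), MeOH, 0 °C
Reagents that add atoms: methanol CO
Why: Light expels N2 from the cyclic α-diazoketone and C4a migrates from the carbonyl carbon to the diazo carbon with retention (Wolff rearrangement), giving ketene 14, to which methanol adds before the ester enol ketonises to 15. The closest known reaction type is the photochemical Wolff ring contraction of cyclic 2-diazoketones to ring-contracted cycloalkanecarboxylates. The six-membered carbocycle is not closed by a cyclisation but arises from the seven-membered ring by this 1,2-alkyl shift, the former carbonyl carbon becoming exocyclic C1′. The new stereocentre C5 is set on ketonisation: allylic 1,3-strain with the N-Boc group and with the exocyclic enol places the C4a–C4 bond axial on the carbocycle, so the proton should enter C5 anti to it and give H5 cis to H4a, which is also the equatorial, thermodynamically preferred ester. Which carbon is extruded is fixed by the position of the diazo group, and rearrangement should win over O–H insertion or 1,2-hydride shift because the ring locks the diazoketone in the s-Z geometry.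

**Step 10**
Reactants: 15 1-tert-butyl 5-methyl (2R,3R,4aR,5R,8aS)-3-(benzyloxy)-2-methyloctahydroquinoline-1,5(2H)-dicarboxylate
Product: 16 tert-butyl (2R,3R,4aR,5R,8aS)-3-(benzyloxy)-5-formyl-2-methyloctahydroquinoline-1(2H)-carboxylate
Conditions: i-Bu2AlH (1.1 equiv), CH2Cl2, −78 °C; aq potassium sodium tartrate
Reagents that add atoms: none
Why: Low-temperature i-Bu2AlH reduction of the ester should stop at the tetrahedral aluminium hemiacetal, which releases the aldehyde on work-up without touching C5.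

**Step 11**
Reactants: 16 tert-butyl (2R,3R,4aR,5R,8aS)-3-(benzyloxy)-5-formyl-2-methyloctahydroquinoline-1(2H)-carboxylate
Product: 17 tert-butyl (2R,3R,4aR,5S,8aS)-3-(benzyloxy)-5-ethenyl-2-methyloctahydroquinoline-1(2H)-carboxylate
Conditions: Ph3PCH3Br, KOt-Bu, THF, 0 °C to rt
Reagents that add atoms: methyltriphenylphosphonium bromide C[P+](c1ccccc1)(c1ccccc1)c1ccccc1.[Br-]
Why: Wittig methylenation of the α-branched aldehyde should be faster than enolisation, so C5 is kept (its descriptor changes only through the priority rules).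

**Step 12**
Reactants: 18 (2R)-2-propyloxirane
Product: 19 (4R)-oct-7-en-4-ol
Conditions: CH2=CHCH2MgBr, CuI (10 mol %), THF, −30 °C; aq NH4Cl
Reagents that add atoms: allylmagnesium bromide C=CC[Mg]Br
Why: Copper-catalysed SN2 opening of the terminal epoxide at its unsubstituted carbon leaves the purchased C–O stereocentre, the later C5′, untouched.

**Step 13**
Reactants: 19 (4R)-oct-7-en-4-ol
Product: 20 tert-butyl(dimethyl){[(4R)-oct-7-en-4-yl]oxy}silane
Conditions: TBSCl, imidazole, DMF, rt
Reagents that add atoms: tert-butyldimethylsilyl chloride CC(C)(C)[Si](C)(C)Cl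
Why: Standard silylation of the secondary alcohol gives the silyl ether that keeps C5′–OH apart from C3–OH in the end game.

**Step 14**
Reactants: 17 tert-butyl (2R,3R,4aR,5S,8aS)-3-(benzyloxy)-5-ethenyl-2-methyloctahydroquinoline-1(2H)-carboxylate; 20 tert-butyl(dimethyl){[(4R)-oct-7-en-4-yl]oxy}silane
Product: 21 tert-butyl (2R,3R,4aR,5S,8aS)-3-(benzyloxy)-5-[(1E,5R)-5-{[tert-butyl(dimethyl)silyl]oxy}oct-1-en-1-yl]-2-methyloctahydroquinoline-1(2H)-carboxylate
Conditions: second-generation Grubbs catalyst (5 mol %), 20 (3 equiv), CH2Cl2, 40 °C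
Reagents that add atoms: none
Why: Olefin cross-metathesis between the unhindered terminal alkene 20 (in excess) and the allylically branched vinyl group of 17 should favour the cross product with loss of ethene; alkene geometry is irrelevant because the double bond is hydrogenated next.

**Step 15**
Reactants: 21 tert-butyl (2R,3R,4aR,5S,8aS)-3-(benzyloxy)-5-[(1E,5R)-5-{[tert-butyl(dimethyl)silyl]oxy}oct-1-en-1-yl]-2-methyloctahydroquinoline-1(2H)-carboxylate
Product: 22 tert-butyl (2R,3R,4aR,5R,8aS)-5-[(5R)-5-{[tert-butyl(dimethyl)silyl]oxy}octyl]-3-hydroxy-2-methyloctahydroquinoline-1(2H)-carboxylate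
Conditions: H2 (1 atm), Pd(OH)2/C, EtOAc, rt
Reagents that add atoms: none
Why: Catalytic hydrogenation saturates the side-chain alkene and hydrogenolyses the benzyl ether in one operation, leaving carbamate, silyl ether and all stereocentres intact.

**Step 16**
Reactants: 22 tert-butyl (2R,3R,4aR,5R,8aS)-5-[(5R)-5-{[tert-butyl(dimethyl)silyl]oxy}octyl]-3-hydroxy-2-methyloctahydroquinoline-1(2H)-carboxylate; 23 (2E)-oct-2-enoic acid
Product: 24 tert-butyl (2R,3S,4aR,5R,8aS)-5-[(5R)-5-{[tert-butyl(dimethyl)silyl]oxy}octyl]-2-methyl-3-{[(2E)-oct-2-enoyl]oxy}octahydroquinoline-1(2H)-carboxylate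
Conditions: PPh3, DIAD, toluene, 0 °C to rt
Reagents that add atoms: none
Why: Mitsunobu esterification: the enoate should displace the equatorial C3 oxyphosphonium group by SN2 attack along the open axial trajectory, inverting C3 to the trans-2,3 arrangement of the target while installing the ester, and an equatorial leaving group has no antiperiplanar hydrogen for elimination.

**Step 17**
Reactants: 24 tert-butyl (2R,3S,4aR,5R,8aS)-5-[(5R)-5-{[tert-butyl(dimethyl)silyl]oxy}octyl]-2-methyl-3-{[(2E)-oct-2-enoyl]oxy}octahydroquinoline-1(2H)-carboxylate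
Product: 25 (2R,3S,4aR,5R,8aS)-5-[(5R)-5-hydroxyoctyl]-2-methyldecahydroquinolin-3-yl (2E)-oct-2-enoate
Conditions: CF3CO2H/H2O 9:1, 0 °C to rt; then aq NaHCO3
Reagents that add atoms: none
Why: Acidolysis removes the Boc group and the silyl ether in one operation, the conjugated ester is stable to acid, and the anti arrangement of N and O across C2–C3 should disfavour O-to-N acyl shift on neutralisation.

**Compound list**
1 | ethyl (2E)-but-2-enoate | C/C=C/C(=O)OCC | starting material
2 | ethyl (2S,3R)-3-[(tert-butoxycarbonyl)amino]-2-hydroxybutanoate | C[C@@H](NC(=O)OC(C)(C)C)[C@H](O)C(=O)OCC | intermediate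
3 | ethyl (2S,3R)-2-(benzyloxy)-3-[(tert-butoxycarbonyl)amino]butanoate | C[C@@H](NC(=O)OC(C)(C)C)[C@H](OCc1ccccc1)C(=O)OCC | intermediate
4 | tert-butyl N-[(2R,3S)-3-(benzyloxy)-4-hydroxybutan-2-yl]carbamate | C[C@@H](NC(=O)OC(C)(C)C)[C@H](OCc1ccccc1)CO | intermediate
5 | cycloheptane-1,3-dione | O=C1CC(=O)CCCC1 | starting material
6 | (2S,3R)-3-amino-2-(benzyloxy)butan-1-ol hydrochloride | C[C@@H](N)[C@H](OCc1ccccc1)CO.Cl | intermediate (not isolated)
7 | 3-{[(2R,3S)-3-(benzyloxy)-4-hydroxybutan-2-yl]amino}cyclohept-2-en-1-one | C[C@@H](NC1=CC(=O)CCCC1)[C@H](OCc1ccccc1)CO | intermediate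
8 | (2S,3R)-2-(benzyloxy)-3-[(3-oxocyclohept-1-en-1-yl)amino]butyl methanesulfonate | C[C@@H](NC1=CC(=O)CCCC1)[C@H](OCc1ccccc1)COS(C)(=O)=O | intermediate (not isolated)
9 | (2R,3R)-3-(benzyloxy)-2-methyl-1,2,3,4,6,7,8,9-octahydro-5H-cyclohepta[b]pyridin-5-one | c1ccccc1CO[C@@H]1CC2=C(CCCCC2=O)N[C@@H]1C | intermediate
10 | (2R,3R,4aS,9aS)-3-(benzyloxy)-2-methyldecahydro-5H-cyclohepta[b]pyridin-5-one (cis-fused; H2, H3, H4a, H9a on one face) | c1ccccc1CO[C@@H]1C[C@@H]2C(=O)CCCC[C@@H]2N[C@@H]1C | intermediate
11 | tert-butyl (2R,3R,4aS,9aS)-3-(benzyloxy)-2-methyl-5-oxodecahydro-1H-cyclohepta[b]pyridine-1-carboxylate | c1ccccc1CO[C@@H]1C[C@@H]2C(=O)CCCC[C@@H]2N(C(=O)OC(C)(C)C)[C@@H]1C | intermediate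
12 | tert-butyl (2R,3R,4aS,9aS)-3-(benzyloxy)-2-methyl-5-oxo-6-(trifluoroacetyl)decahydro-1H-cyclohepta[b]pyridine-1-carboxylate (C6 undefined, enolised) | c1ccccc1CO[C@@H]1C[C@@H]2C(=O)C(C(=O)C(F)(F)F)CCC[C@@H]2N(C(=O)OC(C)(C)C)[C@@H]1C | intermediate (not isolated)
13 | tert-butyl (2R,3R,4aS,9aS)-3-(benzyloxy)-6-diazo-2-methyl-5-oxodecahydro-1H-cyclohepta[b]pyridine-1-carboxylate | c1ccccc1CO[C@@H]1C[C@@H]2C(=O)C(=[N+]=[N-])CCC[C@@H]2N(C(=O)OC(C)(C)C)[C@@H]1C | intermediate
14 | tert-butyl (2R,3R,4aR,8aS)-3-(benzyloxy)-2-methyl-5-(oxomethylidene)octahydroquinoline-1(2H)-carboxylate (ketene) | c1ccccc1CO[C@@H]1C[C@@H]2C(=C=O)CCC[C@@H]2N(C(=O)OC(C)(C)C)[C@@H]1C | intermediate (not isolated)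
15 | 1-tert-butyl 5-methyl (2R,3R,4aR,5R,8aS)-3-(benzyloxy)-2-methyloctahydroquinoline-1,5(2H)-dicarboxylate | c1ccccc1CO[C@@H]1C[C@@H]2[C@H](C(=O)OC)CCC[C@@H]2N(C(=O)OC(C)(C)C)[C@@H]1C | intermediate
16 | tert-butyl (2R,3R,4aR,5R,8aS)-3-(benzyloxy)-5-formyl-2-methyloctahydroquinoline-1(2H)-carboxylate | c1ccccc1CO[C@@H]1C[C@@H]2[C@H](C=O)CCC[C@@H]2N(C(=O)OC(C)(C)C)[C@@H]1C | intermediate
17 | tert-butyl (2R,3R,4aR,5S,8aS)-3-(benzyloxy)-5-ethenyl-2-methyloctahydroquinoline-1(2H)-carboxylate | c1ccccc1CO[C@@H]1C[C@@H]2[C@H](C=C)CCC[C@@H]2N(C(=O)OC(C)(C)C)[C@@H]1C | intermediate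
18 | (2R)-2-propyloxirane ((R)-1,2-epoxypentane) | CCC[C@@H]1CO1 | starting material
19 | (4R)-oct-7-en-4-ol | C=CCC[C@H](O)CCC | intermediate
20 | tert-butyl(dimethyl){[(4R)-oct-7-en-4-yl]oxy}silane | C=CCC[C@H](O[Si](C)(C)C(C)(C)C)CCC | intermediate
21 | tert-butyl (2R,3R,4aR,5S,8aS)-3-(benzyloxy)-5-[(1E,5R)-5-{[tert-butyl(dimethyl)silyl]oxy}oct-1-en-1-yl]-2-methyloctahydroquinoline-1(2H)-carboxylate (E isomer drawn) | c1ccccc1CO[C@@H]1C[C@@H]2[C@H](/C=C/CC[C@H](O[Si](C)(C)C(C)(C)C)CCC)CCC[C@@H]2N(C(=O)OC(C)(C)C)[C@@H]1C | intermediate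
22 | tert-butyl (2R,3R,4aR,5R,8aS)-5-[(5R)-5-{[tert-butyl(dimethyl)silyl]oxy}octyl]-3-hydroxy-2-methyloctahydroquinoline-1(2H)-carboxylate | O[C@@H]1C[C@@H]2[C@H](CCCC[C@H](O[Si](C)(C)C(C)(C)C)CCC)CCC[C@@H]2N(C(=O)OC(C)(C)C)[C@@H]1C | intermediate
23 | (2E)-oct-2-enoic acid | CCCCC/C=C/C(=O)O | starting material
24 | tert-butyl (2R,3S,4aR,5R,8aS)-5-[(5R)-5-{[tert-butyl(dimethyl)silyl]oxy}octyl]-2-methyl-3-{[(2E)-oct-2-enoyl]oxy}octahydroquinoline-1(2H)-carboxylate | CCCCC/C=C/C(=O)O[C@H]1C[C@@H]2[C@H](CCCC[C@H](O[Si](C)(C)C(C)(C)C)CCC)CCC[C@@H]2N(C(=O)OC(C)(C)C)[C@@H]1C | intermediate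
25 | (2R,3S,4aR,5R,8aS)-5-[(5R)-5-hydroxyoctyl]-2-methyldecahydroquinolin-3-yl (2E)-oct-2-enoate | CCCCC/C=C/C(=O)O[C@H]1C[C@@H]2[C@H](CCCC[C@H](O)CCC)CCC[C@@H]2N[C@@H]1C | target

**Total step count:** 17 steps.
**Longest linear sequence:** 15 steps (steps 1–11 and 14–17); steps 12–13 form the side-chain branch.

**Steps most likely to fail**

Step 6: the electron-rich tetrasubstituted enaminone may be hydrogenated with poor facial selectivity, or the ketone may be reduced as well. The fallback sets out from 9. The nitrogen is acylated first (Boc2O, DMAP, MeCN) to the N-Boc enaminone F1, in which allylic 1,3-strain forces the C2 methyl group axial over one face and the double bond is less electron-rich. Hydrogenation over Pt/C in EtOAc should then add hydrogen anti to the methyl group and give 11 directly, where the fallback rejoins the route; step 7 is then not needed.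

Step 9: the ester enol formed from the ketene and methanol may ketonise with poor facial selectivity at C5. The fallback sets out from the epimer mixture of 15 and corrects C5 by kinetic protonation of a preformed enolate, not by the photolysis medium. Deprotonation (LiN(i-Pr)2, THF, −78 °C) gives the lithium ester enolate F2, which is quenched at −78 °C with a hindered proton donor (2,6-di-tert-butylphenol) from the face anti to the axial C4a–C4 bond. This returns to 15.

Step 16: the weakly acidic, Michael-accepting enoic acid may fail as Mitsunobu partner at the hindered C3 (slow displacement, ester formed with retention through an acyloxyphosphonium ion, or phosphine addition to the enoate). The fallback sets out from 22 and separates inversion from acylation. Mitsunobu reaction with 4-nitrobenzoic acid (PPh3, DIAD) gives the inverted 4-nitrobenzoate F3. Methanolysis (K2CO3, MeOH) gives the (3S)-alcohol F4. Carbodiimide esterification with 23 (EDC·HCl, DMAP, CH2Cl2), which proceeds with retention, rejoins the route at 24.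

**Further compounds**
F1 | step 6 | tert-butyl (2R,3R)-3-(benzyloxy)-2-methyl-5-oxo-2,3,4,5,6,7,8,9-octahydro-1H-cyclohepta[b]pyridine-1-carboxylate | c1ccccc1CO[C@@H]1CC2=C(CCCCC2=O)N(C(=O)OC(C)(C)C)[C@@H]1C
F2 | step 9 | lithium ester enolate of 15 (C5 exocyclic methoxy-oxido-methylidene) | c1ccccc1CO[C@@H]1C[C@@H]2C(=C([O-])OC)CCC[C@@H]2N(C(=O)OC(C)(C)C)[C@@H]1C.[Li+]
F3 | step 16 | tert-butyl (2R,3S,4aR,5R,8aS)-5-[(5R)-5-{[tert-butyl(dimethyl)silyl]oxy}octyl]-2-methyl-3-[(4-nitrobenzoyl)oxy]octahydroquinoline-1(2H)-carboxylate | O=C(O[C@H]1C[C@@H]2[C@H](CCCC[C@H](O[Si](C)(C)C(C)(C)C)CCC)CCC[C@@H]2N(C(=O)OC(C)(C)C)[C@@H]1C)c1ccc(cc1)[N+](=O)[O-]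
F4 | step 16 | tert-butyl (2R,3S,4aR,5R,8aS)-5-[(5R)-5-{[tert-butyl(dimethyl)silyl]oxy}octyl]-3-hydroxy-2-methyloctahydroquinoline-1(2H)-carboxylate | O[C@H]1C[C@@H]2[C@H](CCCC[C@H](O[Si](C)(C)C(C)(C)C)CCC)CCC[C@@H]2N(C(=O)OC(C)(C)C)[C@@H]1C
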